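**Retrosynthetic overview**
1. Target 10 ⇐ triol 9 by regioselective double benzoylation (primary OH and the less hindered ring OH).
2. Triol 9 ⇐ anti-bis-epoxide 7 by a double base-promoted epoxide → allylic alcohol transposition; both ring C–O stereocentres and the diene come from the two oxiranes.
3. Bis-epoxide 7 ⇐ dienol 5 by a one-flask Sharpless / vanadium bis-epoxidation; both oxiranes form in this operation and fix the trans (5R,6R) relationship.
4. Dienol 5 ⇐ 1-acetoxybutadiene 1 + acrolein 2 (Diels–Alder, elimination, reduction).
Ring order: carbocycle first, then the two oxiranes together, then both oxiranes are opened again.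

Assumption: the target SMILES is read as the trans-(5R,6R) isomer; commercial 1-acetoxy-1,3-butadiene (E/Z mixture) is used in excess and only its reactive E isomer is listed as 1.

**Step 1**
Reactants: 1 (E)-buta-1,3-dien-1-yl acetate; 2 acrolein
Product: 5 (cyclohexa-1,3-dien-1-yl)methanol, via acetoxy aldehyde 3 (not isolated), via dienal 4 (not isolated)
Conditions: 1 (1.5 equiv), PhMe, BHT (cat.), 80 °C; DBU, 0 °C; then MeOH, CeCl3·7H2O, NaBH4, −20 °C
Reagents that add atoms: none
Why: A normal-demand Diels–Alder reaction gives the "ortho" adduct, DBU removes AcOH by E1cB elimination to the conjugated dienal, and Luche 1,2-reduction of the crude air-sensitive dienal gives the achiral dienol, so no stereocentre survives this step.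

**Step 2**
Reactants: 5 (cyclohexa-1,3-dien-1-yl)methanol
Product: 7 [(1R,2S,4S,7R)-3,8-dioxatricyclo[5.1.0.0²,⁴]octan-4-yl]methanol, via monoepoxide 6 (not isolated)
Conditions: Ti(OiPr)4 (10 mol %), L-(+)-DIPT (12 mol %), TBHP (3 equiv, decane), 4 Å MS, CH2Cl2, −20 °C; then VO(acac)2 (5 mol %), 0 °C → rt
Reagents that add atoms: tert-butyl hydroperoxide, CC(C)(C)OO
Why: Proposed new method: a Sharpless asymmetric epoxidation with L-(+)-tartrate places the first oxygen on the allylic trisubstituted alkene (Ti–tartrate face control, ≥90% ee expected) to give the (1S,6S)-epoxy alcohol, and VO(acac)2 added to the same flask then uses the remaining TBHP and the CH2OH group, which lies on the ring face opposite the first oxirane, for a hydroxyl-directed epoxidation of the remaining alkene on that face, so both oxiranes and the trans relationship of the two future carbinol carbons are set in one operation; the closest known reactions are the Sharpless epoxidation of 2,4-dien-1-ols and vanadium-catalysed hydroxyl-directed epoxidation of bishomoallylic alcohols.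

**Step 3**
Reactants: 7 [(1R,2S,4S,7R)-3,8-dioxatricyclo[5.1.0.0²,⁴]octan-4-yl]methanol
Product: 9 (1R,2R)-3-(hydroxymethyl)cyclohexa-3,5-diene-1,2-diol, via epoxy diol 8 (not isolated)
Conditions: LDA (5 equiv), THF–DMPU, −40 °C → rt; H2O, 0 °C
Reagents that add atoms: none
Why: The base-promoted epoxide → allylic alcohol rearrangement (Crandall–Rickborn syn-β-elimination, as in the benzene hydrate synthesis) runs twice, each time removing a ring CH2 proton and breaking the outer C–O bond (the CH2O⁻ group is deactivated as its alkoxide and the second opening is allylically activated), so both double bonds move into the diene while the two inner C–O bonds and their configurations are untouched.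

**Step 4**
Reactants: 9 (1R,2R)-3-(hydroxymethyl)cyclohexa-3,5-diene-1,2-diol
Product: 10 [(5R,6R)-5-(benzoyloxy)-6-hydroxycyclohexa-1,3-dien-1-yl]methyl benzoate
Conditions: BzCl (2.05 equiv), pyridine, CH2Cl2, −40 → −20 °C; NaHCO3 work-up
Reagents that add atoms: benzoyl chloride, O=C(Cl)c1ccccc1
Why: In this regioselective acylation the primary allylic OH reacts first and, of the two secondary OH groups, the C-5 OH is more accessible than the C-6 OH, which is flanked by the CH2OBz-bearing sp2 carbon, and no stereocentre is touched.

**Compound list**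
1 | (E)-buta-1,3-dien-1-yl acetate | CC(=O)O/C=C/C=C | starting material
2 | acrolein (prop-2-enal) | C=CC=O | starting material
3 | cis-2-acetoxycyclohex-3-ene-1-carbaldehyde (racemic, one enantiomer drawn) | CC(=O)O[C@@H]1C=CCC[C@@H]1C=O | intermediate
4 | cyclohexa-1,3-diene-1-carbaldehyde | O=CC1=CC=CCC1 | intermediate
5 | (cyclohexa-1,3-dien-1-yl)methanol | OCC1=CC=CCC1 | intermediate
6 | [(1S,6S)-7-oxabicyclo[4.1.0]hept-4-en-1-yl]methanol | OC[C@@]12CCC=C[C@@H]1O2 | intermediate
7 | [(1R,2S,4S,7R)-3,8-dioxatricyclo[5.1.0.0²,⁴]octan-4-yl]methanol (anti-bis-epoxide, oxirane oxygens on opposite ring faces) | OC[C@@]12CC[C@H]3O[C@H]3[C@@H]1O2 | intermediate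
8 | (1S,2R,6R)-3-(hydroxymethyl)-7-oxabicyclo[4.1.0]hept-3-en-2-ol | OCC1=CC[C@H]2O[C@H]2[C@@H]1O | intermediate
9 | (1R,2R)-3-(hydroxymethyl)cyclohexa-3,5-diene-1,2-diol (trans) | OCC1=CC=C[C@@H](O)[C@@H]1O | intermediate
10 | [(5R,6R)-5-(benzoyloxy)-6-hydroxycyclohexa-1,3-dien-1-yl]methyl benzoate | O=C(OCC1=CC=C[C@@H](OC(=O)c2ccccc2)[C@@H]1O)c1ccccc1 | target

**Total step count:** 4. **Longest linear sequence:** 4.

**Steps most likely to fail and fallbacks**

Step 2 (one-flask bis-epoxidation). The risks are Lewis-acid opening of the vinyl epoxy alcohol 6, retardation of the vanadium step by tartrate, and an ee below that needed (upgrade by recrystallisation of 10). The fallback sets out from 5 and comes back at 7. The metal relay is given up: the Sharpless epoxidation is run alone and 6 is isolated. The second oxirane is then made in a separate, metal-free step (mCPBA, NaHCO3, CH2Cl2, 0 °C). Here the substrate chooses the face: attack anti to the allylic oxirane oxygen, reinforced by hydrogen bonding to the CH2OH group. No new compound arises.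

Step 3 (double transposition). The risks are proton removal from the exocyclic CH2O carbon, aminolysis of an oxirane, and incomplete first elimination. The fallback sets out from 7 and comes back at 9. The disubstituted oxirane is opened first and separately: PhSeNa [(PhSe)2, NaBH4, EtOH] attacks its carbon remote from the other oxirane to give the trans hydroxy selenide F1. H2O2/pyridine then oxidises selenium, and the selenoxide eliminates syn, away from the carbinol carbon, to the epoxy allylic diol F2. The one remaining elimination is now allylically activated and needs only LDA (3 equiv, THF, −78 → 0 °C) to give 9.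

Step 4 (selective double benzoylation). The risks are over-acylation at C-6, a 5/6 regioisomer mixture, and acid-promoted aromatisation. The fallback sets out from 9 and comes back at 10. PhB(OH)2 (PhMe, 4 Å MS) ties the 1,3-diol (CH2OH plus the neighbouring ring OH) into the six-membered cyclic phenylboronate F3, leaving only the C-5 hydroxyl free. BzCl/pyridine gives the boronate benzoate F4, and exchange with pinacol releases the diol monobenzoate F5. The primary allylic OH is then benzoylated alone (BzCl 1.0 equiv, 2,4,6-collidine, CH2Cl2, −78 °C) to give 10.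

**Further compounds**
F0 | step 2 | none | none
F1 | step 3 | (1S,2S,3S,6S)-6-(hydroxymethyl)-3-(phenylselanyl)-7-oxabicyclo[4.1.0]heptan-2-ol | OC[C@@]12CC[C@H]([Se]c3ccccc3)[C@@H](O)[C@@H]1O2
F2 | step 3 | (1S,2R,6S)-6-(hydroxymethyl)-7-oxabicyclo[4.1.0]hept-3-en-2-ol | OC[C@@]12CC=C[C@@H](O)[C@@H]1O2
F3 | step 4 | (8R,8aR)-2-phenyl-8,8a-dihydro-4H-1,3,2-benzodioxaborinin-8-ol (cyclic phenylboronate of 9 across CH2O and the adjacent ring O) | B1(c2ccccc2)OCC3=CC=C[C@@H](O)[C@@H]3O1
F4 | step 4 | (8R,8aR)-2-phenyl-8,8a-dihydro-4H-1,3,2-benzodioxaborinin-8-yl benzoate | B1(c2ccccc2)OCC3=CC=C[C@@H](OC(=O)c4ccccc4)[C@@H]3O1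
F5 | step 4 | (1R,6R)-6-hydroxy-5-(hydroxymethyl)cyclohexa-2,4-dien-1-yl benzoate | OCC1=CC=C[C@@H](OC(=O)c2ccccc2)[C@@H]1O
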